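Protic impurity first: from Tuesday's 2.5 mM to Sunday's 10 mM, the last target reading falls from 69% to 35%. Tuesday's starting material already reads 1% at 1.33 min.

| flask | starting material | partner | protic impurity | free catalyst | remark | time |
|---|---|---|---|---|---|---|
| Tuesday's | 0.0050 M | 0.020 M | 2.5 mM | 13 µM | run made earlier |  |
| Sunday's | 0.0050 M | 0.020 M | 10 mM | 13 µM | run made earlier |  |
| Thursday's | 0.0075 M | 0.020 M | 5 mM | 13 µM | run made earlier |  |
| flask | 0.0050 M | 0.0200 M | 5.00 mM | 13 µM |  | 15 min |

| run | time / min | starting material / % | target / % |
|---|---|---|---|
| Tuesday's | 1.33 | 1 | 71 |
| Tuesday's | 3.00 | 1 | 71 |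
| Tuesday's | 6.00 | 1 | 70 |
| Tuesday's | 15.0 | 0 | 69 |
| Sunday's | 1.33 | 1 | 30 |
| Sunday's | 3.00 | 1 | 33 |
| Sunday's | 6.00 | 2 | 31 |
| Sunday's | 15.0 | 0 | 35 |
| Thursday's | 4.00 | 0 | 58 |
| Thursday's | 8.00 | 0 | 56 |
| Thursday's | 12.0 | 0 | 55 |
| Thursday's | 15.0 | 0 | 55 |

(standard deviation of a reading: 1.5 percentage points)

- the numbers in the tables scatter with a standard deviation of 1.5 percentage points
- the reaction counts as stopped when no species that holds the starting material changes by six tenths of a point or more over the second half of the time

1. which holds at 15 min: what has brought the reaction to rest, or that it has not come to rest (forward and back rates have come level / no working catalyst is left / the partner has run out first / all of the starting material has reacted / it is still moving)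
2. part of the starting material gone at 15 min
3. the target standing at 15 min, as a percentage of the starting material charged

My reckoning assumes that starting material becomes target with a steady rate constant and is lost with a rate constant proportional to the standing impurity h. Target per loss is then K/h, a selectivity factor in concentration form, so K = P/ln(H/h), with P the target and H the impurity charged.

| run | mean target | K |
|---|---|---|
| Tuesday's | 70.2% | 3.89 mM |
| Sunday's | 32.2% | 3.90 mM |

Take their mean, the balance concentration K, the impurity level at which both paths run level: 3.89 mM. Fold the new flask into N = H/K = 1.28, the impurity charge in units of K. The first share of target, K/(K+H), reckoned with the impurity still at its charge, is 43.8%.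

Test it on Thursday's run, which has the same N but whose readings average 56.0%, more than that share. One number is not enough, so go round again: put the first share back and use for H the mean of the impurity's charge and its end. Thursday's run then reckons 57.4%, and the new flask 52.0%, with its starting material reacted.

The forecast, by its own route through the partner, said all of the starting material has reacted, conversion 100%, target 52% (48% to 56%): “the yield is set by competition, not time”.

The flask gives all of the starting material has reacted, conversion 100%, target 52.2%.

    catalyst intermediate C → free catalyst + target (k = 3730 s⁻¹)
    starting material + protic impurity → quenched substrate (k = 69.4 M⁻¹ s⁻¹)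
    partner + catalyst intermediate A → catalyst intermediate B (k = 1.49 × 10⁵ M⁻¹ s⁻¹)
    starting material + free catalyst → catalyst intermediate A (k = 27000 M⁻¹ s⁻¹)
    catalyst intermediate B → released group + catalyst intermediate C (k = 279 s⁻¹)

In the flask, 52% of the impurity stands at the end, and K times ln(H/h) reckons 2.54 mM of target, against 2.61 mM of released group. Now charge 0.013 M of impurity in the neighbour: N is 3.34, the first share 23.0%, and the second round 26.0%. That neighbour flask ends with 72% of its impurity standing and 26.7% target.

Readings and results were computed for an exercise, noise included.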